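At early times the flask (east, 25 °C) climbs quickly: G reads 22% at 8.00 min and 36% at 25.0 min, and no later reading stands higher, the last being 30% at 90.0 min. The west run, at 31 °C, goes flat by the same reading, but higher.

| flask | E | Z | D | temperature | remark | time |
|---|---|---|---|---|---|---|
| east | 0.25 M | 17 mM (held) | 11 mM | 25 °C | the very flask that is asked about, followed so far |  |
| west | 0.25 M | 17 mM (held) | 11 mM | 31 °C | run made earlier |  |
| flask | 0.25 M | 17 mM (held) | 11 mM | 25 °C |  | 1.5 h |

- east (time / min: G / %): 8.00: 22; 25.0: 36; 40.0: 33; 60.0: 34; 90.0: 30
- west (time / min: G / %): 8.00: 30; 25.0: 43; 40.0: 40; 60.0: 41; 90.0: 42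

(scatter of a reading: 1.5 percentage points)

1. G, in percent of the E first charged, at 1.5 h
2. what to do for the largest gain in G; "none" if nothing gains more than 2 percentage points (Saturday's / Monday's / Friday's / Wednesday's / none)
3. G present, with what was taken out counted in, in percent of the E first charged, after Saturday's
4. G present, with what was taken out counted in, in percent of the E first charged, after Friday's

- Saturday's: change nothing and wait 25 min more
- Monday's: at 1.5 h take out 90% of the G then present, then wait 25 min
- Friday's: at 1.5 h add D, 50.0% of the amount charged, then wait 25 min
- Wednesday's: at 1.5 h raise the temperature by 20 K, then wait 25 min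

- G that was removed still counts
- the numbers in the tables scatter by 1.5 percentage points (one standard deviation)
- at the start none of Z is in solution
- additions bring no volume worth counting

For whoever takes over the bench: follow one unit of charged E. Once the curve is flat, that unit stands as G with a chance equal to the mean of the flat readings, and otherwise as something that is not G.

east: chance of G 33.2%, odds against 2.01

west: chance of G 41.5%, odds against 1.41

These odds against G, the not-G part over the G part on the flat stretch, are the quantity to carry. Warming by 6.00 K divides them by 1.42. This reckoning reads them as a balance, which is a judgement and no proof. On that reading the flask at 1.5 h holds 33.2% of G, and neither waiting nor adding D changes the odds, so Saturday's and Friday's are not worth doing. Two actions remain, with the step taken as a steady factor per kelvin: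

Monday's: G taken out, the rest returns to the same odds, total 53.2%

Wednesday's: odds 0.618, G 61.8%

Wednesday's therefore gives more than Monday's, and it is the one to choose.

The forecast says 33.5% now, 33.5% after Saturday's, 33.5% after Friday's, and Wednesday's as best, a little above this reckoning on the first three. Its grounds: “So the stall is either equilibrium or a dead catalyst, and these curve shapes cannot separate the two.”

The flask gives 32.3%, then 32.3% after Saturday's, 32.3% after Friday's and 64.0% after Wednesday's.

    2 D ⇌ L, settled at all times (K = 1400 L mol⁻¹, ΔH = −28.0 kJ mol⁻¹)
    Z ⇌ X, rate k2*(csat - [X]) (kL = 0.0370 s⁻¹)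
    G + D ⇌ J + D, rate k3*[D]*[G] forward; the back reaction follows from the equilibrium constant (K = 2.10, k = 1.30 L mol⁻¹ s⁻¹, Ea = 37.0 kJ mol⁻¹, ΔH = −52.0 kJ mol⁻¹)
    E + X + D → D + G (k = 55.0 L² mol⁻² s⁻¹, Ea = 38.0 kJ mol⁻¹)
    (constants at 25 °C)

In the flask the relaxation half-life of G and J at 90.0 min, by the step between them alone and counted both ways together, is 3.32 min, short against 1.5 h, and at 90.0 min E stands at 0.0219%, with J at 67.7% against G at 32.3%, which makes the odds 2.10. For a repeat at 50 °C the carried step gives odds of 0.460, and that repeat holds J at 29.3% against G at 70.7%, odds of 0.414.

All runs were computed for an exercise.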